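## Structural features

The target is an 8–5′ neolignan sulfate: a 2,3-dihydrobenzofuran whose benzo ring (ring A) and oxygen heterocycle (ring B) share C3a–C7a, with a guaiacyl group (ring C, 4-hydroxy-3-methoxyphenyl) on C2. Ring A carries a methoxy group at C7 beside the ring oxygen O1 and, at C5, a propyl chain ending in a hydrogen sulfate ester; C3 carries a hydroxymethyl group. C2 (S) and C3 (R) are neighbouring stereocentres, with the aryl and hydroxymethyl groups on opposite faces of ring B. The fragile parts are the alkyl hydrogen sulfate (a strong acid, best carried as a salt), the O1–C2 bond (a para-hydroxybenzyl aryl ether that acid can ionise and palladium can hydrogenolyse) and the electron-rich free phenol. The real difficulty is twofold: the absolute configuration at C3, a carbon with no heteroatom, and telling three hydroxyl groups apart so that only the chain terminus is sulfated. The relative configuration is the easy part and is what the plan exploits: C2 is benzylic and para to the oxygen of ring C, so O1–C2 can be made by capture of a stabilised cation by the ring A phenol oxygen and can reopen until the trans arrangement with C3 is reached. The descriptors were checked and agree: the (1S,2R) syn diol expected from the (S)-configured auxiliary closes with net retention at the carbinol carbon to the (2S,3R) ring, and no structure needed correction.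

## Logic of the disconnections

**23 from 21 (through 22).** Cut: the two benzyl–oxygen bonds, on the ring C phenol and on the C3 hydroxymethyl group; the sulfate only changes its counter-ion. Reason: both hydroxyls must be blocked while the sulfate is installed, and benzyl ethers leave under neutral hydrogenolysis, which a sulfate salt tolerates. Gain: 21 is a stable salt with no free hydroxyl. Demand: hydrogenolysis must stop before the benzylic O1–C2 bond is touched, and the final protonation must be cold and short.

**21 from 19.** Cut: the S–O bond of the sulfate ester. Reason: 19 has exactly one free hydroxyl, at the chain terminus, so sulfation needs no selectivity. Gain: a neutral, chromatographable alcohol. Demand: a buffered, non-acidic sulfating agent, because O1–C2 is acid-labile.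

**19 from 18.** Cut: O1–C2, opening ring B. Reason: this bond joins a phenol oxygen to a carbon that ionises easily, and its formation is reversible, so the trans relationship follows from C3 alone. Gain: an open-chain 1,2-diarylpropane in which only C3 matters; the carbinol configuration becomes irrelevant. Demand: ionisation only at the carbinol carbon, capture by the phenol and not elimination, and enough reversibility to reach trans. Design point: in 18 the C3 hydroxymethyl group is already a benzyl ether and the chain hydroxyl is free, so 19 emerges ready for sulfation and the endgame is two steps.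

**18 from 17, and 17 from 15.** Cut: two Si–O bonds (ring A phenol and chain terminus), then the benzyl–oxygen bond at the primary hydroxyl. Reason: one silyl type on both positions lets a single fluoride step unmask exactly the two hydroxyls 18 needs; the benzyl group goes onto the diol, where a tin acetal distinguishes primary from secondary oxygen. Gain: 15, a plain 1,3-diol. Demand: regioselective mono-benzylation without strong base, which could move the aryl silyl group onto an alkoxide.

**15 from 14, and 14 from 10 and 11.** Cut: the acyl–nitrogen bond (at the reduction level), then C2–C3 (ring numbering). Reason: C2–C3 joins the two aryl halves where an enolate and an aldehyde are both available, and the auxiliary in 10 fixes C3. Gain: two fragments of similar size, one bought. Demand: control of the enolate face. The syn/anti ratio at the carbinol is of little consequence because step 12 converges there. The reduction must not epimerise the acidic α-aryl centre or reverse the aldol.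

**10 from 7 and 8.** Cut: the N–acyl bond. Reason: standard attachment of the auxiliary to an arylacetic acid. Gain: 8 is bought and recovered in step 9. Demand: activation that does not enolise the benzylic CH2 into a ketene.

**7 from 6 from 5.** Cut: the C=C bond of an ortho allyl group, read backwards as the source of the CH2CO2H unit. Reason: an allyl group ortho to the phenol is available by sigmatropic rearrangement. Gain: no cross-coupling or homologation chemistry. Demand: the phenol protecting group must not contain an alkene, which is why the phenol is silylated and not allylated, and the oxidations must spare two silyl ethers and an electron-rich ring.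

**5 from 4 from 3 from 2 from 1.** Cut: Si–O bonds; the aryl–allyl C–C bond (through the O-allyl ether); the terminal C–O bond of the chain. Reason: 1 already has ring A with the methoxy group and a three-carbon chain in the correct positions, and its one free ortho position is where the acetic acid arm must go. Gain: a commodity starting material. Demand: hydroboration before the second allyl group is introduced, so the two allyl groups never coexist.

## Other disconnections considered

**Alternative 1:** Ring A is cut at C5–C6 and C7–C7a, so the arene is assembled last by a Diels–Alder benzannulation. A silyl ketene acetal diene, from γ-deprotonation and O-silylation of a trans-disubstituted α-alkylidene butyrolactone that already holds C2 and C3, would add an acetylenic methyl ketone. The adduct should aromatise by loss of silanol to the 7-acetyl dihydrobenzofuran A1.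
- In favour: both stereocentres sit on a lactone where trans is easy to secure; no benzylic cation is formed; the orientation is electronically well defined (the oxygenated diene terminus pairs with the acyl-bearing alkyne carbon).
- Against here: deprotonation can also occur at C3, giving an aromatic 2-silyloxyfuran and erasing the C3 stereocentre. The acetyl group at C7 must then become methoxy (Baeyer–Villiger oxidation, ester cleavage, O-methylation) in the presence of two electron-rich arenes. The lactone itself needs an enantioselective synthesis about as long as the aldol sequence.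
- Comparison: A1 maps onto the target less directly than 19 because C7 carries the wrong group. Mechanistically the cycloaddition is the equal of the cationic closure in reliability of bond formation and better in that it cannot eliminate or fragment, but worse in the risk to C3. It would be longer by at least three operations. Late variation of the C7 and C5 substituents is a genuine advantage for analogues.

**Alternative 2:** The cut is C2–C3. An aryldiazoacetate on ring A, whose phenol oxygen carries the ring C benzyl group, would be decomposed by Rh2(R-PTTL)4 or its enantiomer. The carbene at C3 inserts into the benzylic C–H bond next to O1, closing ring B as the cis ester A2 with C2 set by the catalyst.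
- In favour: catalytic asymmetric induction with no stoichiometric auxiliary; ring B and the C2–C3 bond in one step; a short substrate synthesis (ester, benzyl ether, diazo transfer).
- Against here: the kinetic product is cis, so C3 must be epimerised with base before the ester is reduced. The ether oxygen is flanked by the C7 methoxy group and the carbene carbon, a crowded arrangement that may lower enantioselectivity. Oxonium ylide formation at O1 followed by a 1,2-benzyl shift (Stevens type) is encouraged by the electron-rich benzyl group. Enantiomeric purity rests on the catalyst alone.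
- Comparison: in step economy this alternative is better, by roughly two or three steps to the ring B stage. In logic the two are equal: each sets one centre absolutely and lets the other follow by equilibration (C2 here, C3 there). The chosen plan is ahead in predictability for this substitution pattern and in separating diastereomers, not enantiomers.

**Alternative 3:** Ring A is cut at C3a–C7a and C6–C7. Ph3PAuNTf2 (monovalent gold) would activate an ethynyl ether on O1; a furan tethered through C3 adds, and the intermediate opens to a phenol with the furan oxygen on C7. Rings A and B close together to the 7-hydroxy dihydrobenzofuran A3.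
- In favour: two rings in one mild catalytic step; ring A regiochemistry fixed by connectivity; the C7 oxygen arrives as a free phenol needing one methylation; O1–C2 is never ionised, so C2 is not at risk.
- Against here: the substrate is a secondary benzylic ethynyl ether, prone to hydration and to thermal loss of ketene. The furan–yne phenol synthesis is established for carbon-substituted alkynes, and an oxygen-substituted alkyne changes the polarisation of the activated triple bond, so the key step would be an untested variant. Both stereocentres must be set in the open chain with no chance of later correction. The 2,4-disubstituted furan bearing the chain is itself a multi-step target.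
- Comparison: equal in that the stereocentres could come from the same aldol logic, and better in forming two rings at once, but clearly longer and less well founded.

Key step: step 12

Assumption: the target is drawn as the free hydrogen sulfate; it is made as its sodium salt and protonated only in the last operation, since the salt is the form that stores. Abbreviations: TBS = tert-butyldimethylsilyl, Bn = benzyl.

## Route

Step 1
Reactants: 1 eugenol (4-allyl-2-methoxyphenol)
Product: 2 dihydroconiferyl alcohol (4-(3-hydroxypropyl)-2-methoxyphenol)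
Conditions: 9-BBN (2.2 equiv), THF, 0 °C to rt; then NaOH, 30% H2O2, 0 °C
Reagents that add atoms: hydrogen peroxide, OO
Why: Hydroboration–oxidation; 9-BBN places boron on the terminal carbon and oxidation gives the primary alcohol. The phenol only consumes one equivalent of borane as an aryl borinate, which the basic peroxide work-up hydrolyses.

Step 2
Reactants: 2 dihydroconiferyl alcohol
Product: 3 3-[4-(allyloxy)-3-methoxyphenyl]propan-1-ol
Conditions: allyl bromide, K2CO3, acetone, reflux
Reagents that add atoms: allyl bromide, C=CCBr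
Why: Williamson ether synthesis; K2CO3 deprotonates only the phenol, so the aliphatic alcohol should stay free.

Step 3
Reactants: 3 3-[4-(allyloxy)-3-methoxyphenyl]propan-1-ol
Product: 4 2-allyl-4-(3-hydroxypropyl)-6-methoxyphenol
Conditions: PhNEt2, 200 °C, sealed tube
Reagents that add atoms: none
Why: Aromatic Claisen rearrangement ([3,3] shift, then tautomerisation); the other ortho carbon carries the methoxy group and the para position is substituted, so a single regioisomer is expected.

Step 4
Reactants: 4 2-allyl-4-(3-hydroxypropyl)-6-methoxyphenol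
Product: 5 bis-TBS ether of 4 (aryl O-TBS and primary alkyl O-TBS)
Conditions: TBSCl (2.5 equiv), imidazole, DMF, rt to 40 °C
Reagents that add atoms: tert-butyldimethylsilyl chloride, CC(C)(C)[Si](C)(C)Cl
Why: Silylation of phenol and primary alcohol with one reagent; a silyl ether is used on the phenol because the next step cleaves an alkene, and both groups can later be removed together.

Step 5
Reactants: 5 bis-TBS ether of 4
Product: 6 2-{2-(TBSO)-5-[3-(TBSO)propyl]-3-methoxyphenyl}acetaldehyde
Conditions: OsO4 (2 mol %), NaIO4 (4 equiv), 2,6-lutidine, dioxane/H2O 3:1, rt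
Reagents that add atoms: osmium tetroxide, O=[Os](=O)(=O)=O; sodium periodate, [Na+].[O-]I(=O)(=O)=O
Why: Lemieux–Johnson oxidation (dihydroxylation, then periodate cleavage); the neutral, lutidine-buffered medium should spare both silyl ethers, and the arylacetaldehyde is used crude.

Step 6
Reactants: 6 the arylacetaldehyde
Product: 7 2-{2-(TBSO)-5-[3-(TBSO)propyl]-3-methoxyphenyl}acetic acid
Conditions: NaClO2, NaH2PO4, 2-methyl-2-butene, t-BuOH/H2O, 0 °C to rt
Reagents that add atoms: sodium chlorite, [Na+].[O-]Cl=O
Why: Pinnick oxidation; 2-methyl-2-butene traps the hypochlorite so the electron-rich ring is not chlorinated.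

Step 7
Reactants: 7 the arylacetic acid; 8 (S)-4-benzyl-2-oxazolidinone
Product: 10 (S)-4-benzyl-3-(2-{2-(TBSO)-5-[3-(TBSO)propyl]-3-methoxyphenyl}acetyl)oxazolidin-2-one, via mixed pivalic anhydride 9 (not isolated)
Conditions: PivCl, Et3N, THF, −20 °C; then LiCl, 8, −20 °C to rt
Reagents that add atoms: none
Why: N-Acylation through a mixed anhydride; the LiCl-activated oxazolidinone attacks the less hindered arylacetyl carbonyl of 9, and no strong base is present to turn the acidic benzylic CH2 into a ketene.

Step 8
Reactants: 10 the N-arylacetyl oxazolidinone; 11 4-(benzyloxy)-3-methoxybenzaldehyde (O-benzylvanillin)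
Product: 14 (S)-4-benzyl-3-[(2S,3S)-3-(4-benzyloxy-3-methoxyphenyl)-3-hydroxy-2-{2-(TBSO)-5-[3-(TBSO)propyl]-3-methoxyphenyl}propanoyl]oxazolidin-2-one, via dibutylboron Z-enolate 12 (not isolated), via dibutylboron aldolate 13 (not isolated)
Conditions: Bu2BOTf, iPr2NEt, CH2Cl2, −78 to 0 °C; 11, −78 to 0 °C; then pH 7 buffer, MeOH, 30% H2O2, 0 °C
Reagents that add atoms: none
Why: Evans syn aldol; the Z boron enolate adds to 11 through a closed chair transition state on the face away from the benzyl group of the auxiliary, which sets C3 (ring numbering) and gives the (S) carbinol. A minor carbinol epimer with the same C3 configuration would be harmless, since both converge in step 12.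

Step 9
Reactants: 14 the syn aldol adduct
Product: 15 (1S,2R)-1-(4-benzyloxy-3-methoxyphenyl)-2-{2-(TBSO)-5-[3-(TBSO)propyl]-3-methoxyphenyl}propane-1,3-diol
Conditions: LiBH4, H2O (2 equiv), THF, 0 °C
Reagents that add atoms: none
Why: Reductive cleavage of the imide with LiBH4 at the exocyclic carbonyl gives the diol and returns 8. The aryl-bearing carbon changes descriptor from S to R only because the priorities change; low temperature limits retro-aldol and epimerisation.

Step 10
Reactants: 15 the 1,3-diol
Product: 17 (1S,2R)-3-(benzyloxy)-1-(4-benzyloxy-3-methoxyphenyl)-2-{2-(TBSO)-5-[3-(TBSO)propyl]-3-methoxyphenyl}propan-1-ol, via dibutylstannylene acetal 16 (not isolated)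
Conditions: Bu2SnO, toluene, reflux (−H2O); then BnBr, Bu4NBr, 90 °C
Reagents that add atoms: benzyl bromide, BrCc1ccccc1
Why: Regioselective O-alkylation through a dibutylstannylene acetal; in the six-membered tin acetal the primary oxygen is the less hindered and more nucleophilic site. The neutral conditions avoid alkoxides that could take the silyl group from the phenol.

Step 11
Reactants: 17 the primary benzyl ether
Product: 18 (1S,2R)-3-(benzyloxy)-1-(4-benzyloxy-3-methoxyphenyl)-2-[2-hydroxy-5-(3-hydroxypropyl)-3-methoxyphenyl]propan-1-ol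
Conditions: TBAF (3 equiv), AcOH (3 equiv), THF, 0 °C to rt
Reagents that add atoms: none
Why: Fluoride desilylation removes the aryl and the primary alkyl silyl ether in one operation; acetic acid keeps the medium near neutral so the benzylic alcohol and C3 are not exposed to base.

Step 12
Reactants: 18 the phenol-bearing benzylic alcohol
Product: 19 3-[(2S,3R)-2-(4-benzyloxy-3-methoxyphenyl)-3-(benzyloxymethyl)-7-methoxy-2,3-dihydro-1-benzofuran-5-yl]propan-1-ol
Conditions: TsOH·H2O (10 mol %), CH2Cl2 (0.02 M), 0 °C to rt; Et3N quench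
Reagents that add atoms: none
Why: TsOH protonates the secondary benzylic hydroxyl and loss of water gives a cation delocalised onto the para benzyloxy oxygen of ring C, in effect a quinone methide oxocarbenium ion. The ring A phenol oxygen, five atoms away, adds to C2 and closes ring B by a 5-exo-trig cycloetherification, forming O1–C2. The closest known reaction type is the acid-mediated cyclisation of ortho-hydroxyaryl benzylic alcohols through para-alkoxybenzyl cations or quinone methides to 2-aryl-2,3-dihydrobenzofurans. C2 is the only new stereocentre and is set under thermodynamic control: the product is itself a para-alkoxybenzyl aryl ether, so it re-ionises under the same acid and ring B opens and closes until the aryl and benzyloxymethyl groups sit trans, with the preset C3 as the controlling element. Either carbinol epimer of 18 would therefore give 19. The step needs chemoselective ionisation, which the substrate secures because only the carbinol carbon has a para oxygen donor; the two benzyl ethers and the primary alcohol give no stabilised cation. It also needs O-capture to win over elimination, intermolecular etherification by the free chain hydroxyl and Friedel–Crafts attack; the five-membered intramolecular closure, high dilution and low temperature favour it, and any intermolecular ether is itself reversible. The benzyloxymethyl oxygen could only form a four-membered oxetanium ion and should not compete.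

Step 13
Reactants: 19 the trans dihydrobenzofuran alcohol
Product: 21 sodium 3-[(2S,3R)-2-(4-benzyloxy-3-methoxyphenyl)-3-(benzyloxymethyl)-7-methoxy-2,3-dihydro-1-benzofuran-5-yl]propyl sulfate, via pyridinium alkyl sulfate 20 (not isolated)
Conditions: SO3·pyridine (3 equiv), pyridine, rt; then aq NaHCO3
Reagents that add atoms: sulfur trioxide–pyridine complex, [O-]S(=O)(=O)[n+]1ccccc1; sodium hydrogen carbonate, [Na+].OC([O-])=O
Why: O-Sulfation of the only free hydroxyl; pyridine keeps the medium basic so O1–C2 is not ionised, and bicarbonate exchanges pyridinium for sodium.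

Step 14
Reactants: 21 the dibenzyl sodium sulfate
Product: 23 3-[(2S,3R)-2-(4-hydroxy-3-methoxyphenyl)-3-(hydroxymethyl)-7-methoxy-2,3-dihydro-1-benzofuran-5-yl]propyl hydrogen sulfate, via sodium salt of the target 22 (not isolated)
Conditions: H2 (1 atm), 10% Pd/C, MeOH, rt; filter; then 1 M HCl (1.0 equiv), 0 °C; C18 desalting
Reagents that add atoms: none
Why: Hydrogenolysis of the aryl and the alkyl benzyl ether in neutral methanol, stopped as soon as both are gone because O1–C2 is itself benzylic; the sulfate salt is inert. One equivalent of HCl at 0 °C then protonates the sulfate and reverse-phase desalting removes NaCl; neither stereocentre is touched.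

## Compound list

1 | eugenol (4-allyl-2-methoxyphenol) | C=CCc1ccc(O)c(OC)c1 | starting material
2 | dihydroconiferyl alcohol, 4-(3-hydroxypropyl)-2-methoxyphenol | OCCCc1ccc(O)c(OC)c1 | intermediate
3 | 3-[4-(allyloxy)-3-methoxyphenyl]propan-1-ol | C=CCOc1ccc(CCCO)cc1OC | intermediate
4 | 2-allyl-4-(3-hydroxypropyl)-6-methoxyphenol | C=CCc1cc(CCCO)cc(OC)c1O | intermediate
5 | tert-butyl{2-allyl-4-[3-(tert-butyldimethylsilyloxy)propyl]-6-methoxyphenoxy}dimethylsilane | C=CCc1cc(CCCO[Si](C)(C)C(C)(C)C)cc(OC)c1O[Si](C)(C)C(C)(C)C | intermediate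
6 | 2-{2-(TBSO)-5-[3-(TBSO)propyl]-3-methoxyphenyl}acetaldehyde | O=CCc1cc(CCCO[Si](C)(C)C(C)(C)C)cc(OC)c1O[Si](C)(C)C(C)(C)C | intermediate
7 | 2-{2-(TBSO)-5-[3-(TBSO)propyl]-3-methoxyphenyl}acetic acid | OC(=O)Cc1cc(CCCO[Si](C)(C)C(C)(C)C)cc(OC)c1O[Si](C)(C)C(C)(C)C | intermediate
8 | (S)-4-benzyl-2-oxazolidinone | O=C1OC[C@H](Cc2ccccc2)N1 | starting material
9 | mixed anhydride of 7 with pivalic acid | CC(C)(C)C(=O)OC(=O)Cc1cc(CCCO[Si](C)(C)C(C)(C)C)cc(OC)c1O[Si](C)(C)C(C)(C)C | intermediate (not isolated)
10 | (S)-4-benzyl-3-(2-{2-(TBSO)-5-[3-(TBSO)propyl]-3-methoxyphenyl}acetyl)oxazolidin-2-one | O=C(Cc1cc(CCCO[Si](C)(C)C(C)(C)C)cc(OC)c1O[Si](C)(C)C(C)(C)C)N1C(=O)OC[C@@H]1Cc1ccccc1 | intermediate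
11 | 4-(benzyloxy)-3-methoxybenzaldehyde (O-benzylvanillin) | COc1cc(C=O)ccc1OCc1ccccc1 | starting material
12 | (Z)-dibutylboron enolate of 10 | CCCCB(CCCC)O/C(=C\c1cc(CCCO[Si](C)(C)C(C)(C)C)cc(OC)c1O[Si](C)(C)C(C)(C)C)N1C(=O)OC[C@@H]1Cc1ccccc1 | intermediate (not isolated)
13 | O-dibutylboryl aldolate of 14 | COc1cc([C@@H](OB(CCCC)CCCC)[C@@H](C(=O)N2C(=O)OC[C@@H]2Cc2ccccc2)c2cc(CCCO[Si](C)(C)C(C)(C)C)cc(OC)c2O[Si](C)(C)C(C)(C)C)ccc1OCc1ccccc1 | intermediate (not isolated)
14 | (S)-4-benzyl-3-[(2S,3S)-3-(4-benzyloxy-3-methoxyphenyl)-3-hydroxy-2-{2-(TBSO)-5-[3-(TBSO)propyl]-3-methoxyphenyl}propanoyl]oxazolidin-2-one | COc1cc([C@@H](O)[C@@H](C(=O)N2C(=O)OC[C@@H]2Cc2ccccc2)c2cc(CCCO[Si](C)(C)C(C)(C)C)cc(OC)c2O[Si](C)(C)C(C)(C)C)ccc1OCc1ccccc1 | intermediate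
15 | (1S,2R)-1-(4-benzyloxy-3-methoxyphenyl)-2-{2-(TBSO)-5-[3-(TBSO)propyl]-3-methoxyphenyl}propane-1,3-diol | COc1cc([C@@H](O)[C@@H](CO)c2cc(CCCO[Si](C)(C)C(C)(C)C)cc(OC)c2O[Si](C)(C)C(C)(C)C)ccc1OCc1ccccc1 | intermediate
16 | (4S,5R)-2,2-dibutyl-4-(4-benzyloxy-3-methoxyphenyl)-5-{2-(TBSO)-5-[3-(TBSO)propyl]-3-methoxyphenyl}-1,3,2-dioxastanninane | COc1cc([C@H]2O[Sn](CCCC)(CCCC)OC[C@H]2c2cc(CCCO[Si](C)(C)C(C)(C)C)cc(OC)c2O[Si](C)(C)C(C)(C)C)ccc1OCc1ccccc1 | intermediate (not isolated)
17 | (1S,2R)-3-(benzyloxy)-1-(4-benzyloxy-3-methoxyphenyl)-2-{2-(TBSO)-5-[3-(TBSO)propyl]-3-methoxyphenyl}propan-1-ol | COc1cc([C@@H](O)[C@@H](COCc2ccccc2)c2cc(CCCO[Si](C)(C)C(C)(C)C)cc(OC)c2O[Si](C)(C)C(C)(C)C)ccc1OCc1ccccc1 | intermediate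
18 | (1S,2R)-3-(benzyloxy)-1-(4-benzyloxy-3-methoxyphenyl)-2-[2-hydroxy-5-(3-hydroxypropyl)-3-methoxyphenyl]propan-1-ol | COc1cc([C@@H](O)[C@@H](COCc2ccccc2)c2cc(CCCO)cc(OC)c2O)ccc1OCc1ccccc1 | intermediate
19 | 3-[(2S,3R)-2-(4-benzyloxy-3-methoxyphenyl)-3-(benzyloxymethyl)-7-methoxy-2,3-dihydro-1-benzofuran-5-yl]propan-1-ol | COc1cc([C@H]2Oc3c(OC)cc(CCCO)cc3[C@@H]2COCc2ccccc2)ccc1OCc1ccccc1 | intermediate
20 | pyridinium 3-[(2S,3R)-2-(4-benzyloxy-3-methoxyphenyl)-3-(benzyloxymethyl)-7-methoxy-2,3-dihydro-1-benzofuran-5-yl]propyl sulfate | COc1cc([C@H]2Oc3c(OC)cc(CCCOS(=O)(=O)[O-])cc3[C@@H]2COCc2ccccc2)ccc1OCc1ccccc1.c1cc[nH+]cc1 | intermediate (not isolated)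
21 | sodium 3-[(2S,3R)-2-(4-benzyloxy-3-methoxyphenyl)-3-(benzyloxymethyl)-7-methoxy-2,3-dihydro-1-benzofuran-5-yl]propyl sulfate | COc1cc([C@H]2Oc3c(OC)cc(CCCOS(=O)(=O)[O-])cc3[C@@H]2COCc2ccccc2)ccc1OCc1ccccc1.[Na+] | intermediate
22 | sodium 3-[(2S,3R)-2-(4-hydroxy-3-methoxyphenyl)-3-(hydroxymethyl)-7-methoxy-2,3-dihydro-1-benzofuran-5-yl]propyl sulfate | COc1cc([C@H]2Oc3c(OC)cc(CCCOS(=O)(=O)[O-])cc3[C@@H]2CO)ccc1O.[Na+] | intermediate (not isolated)
23 | 3-[(2S,3R)-2-(4-hydroxy-3-methoxyphenyl)-3-(hydroxymethyl)-7-methoxy-2,3-dihydro-1-benzofuran-5-yl]propyl hydrogen sulfate | COc1cc([C@H]2Oc3c(OC)cc(CCCOS(=O)(=O)O)cc3[C@@H]2CO)ccc1O | target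

## Step count and least certain steps

Total step count: 14. Longest linear sequence: 14 steps, from 1 to 23; 8 and 11 are bought and enter in steps 7 and 8.

**Step 12 (key step).** The most likely failures are loss of a proton from C3 of the benzylic cation (elimination to a stilbene), fragmentation of the cation with loss of the benzyloxymethyl carbon, intermolecular capture by another molecule, or an incomplete drift to trans. The cation is long-lived enough for these to compete because ring A is electron-rich and the acid is present throughout. The fallback closes the ring by two SN2-type inversions without a free cation. It sets out from 17: Mitsunobu esterification (4-nitrobenzoic acid, PPh3, DIAD) should invert the carbinol to (1R,2R)-3-(benzyloxy)-1-(4-benzyloxy-3-methoxyphenyl)-2-{2-(TBSO)-5-[3-(TBSO)propyl]-3-methoxyphenyl}propyl 4-nitrobenzoate F1. K2CO3 in MeOH would cleave the ester and the aryl silyl ether together to (1R,2R)-3-(benzyloxy)-1-(4-benzyloxy-3-methoxyphenyl)-2-{5-[3-(TBSO)propyl]-2-hydroxy-3-methoxyphenyl}propan-1-ol F2. An intramolecular Mitsunobu etherification (PPh3, DIAD) with a second inversion should give tert-butyl{3-[(2S,3R)-2-(4-benzyloxy-3-methoxyphenyl)-3-(benzyloxymethyl)-7-methoxy-2,3-dihydro-1-benzofuran-5-yl]propoxy}dimethylsilane F3, and TBAF returns to the route at 19.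

**Step 8.** The likely failures are reversal of the aldol addition (the enolate is aryl-stabilised and the aldehyde electron-rich), erosion of enolate facial selectivity, and epimerisation of the acidic α-aryl centre during work-up; each would lower the configurational purity at C3. The fallback changes auxiliary and enolate metal. It sets out from 7: coupling with (S)-4-benzyl-1,3-thiazolidine-2-thione (EDC·HCl, DMAP) gives 2-{2-(TBSO)-5-[3-(TBSO)propyl]-3-methoxyphenyl}-1-[(S)-4-benzyl-2-thioxo-1,3-thiazolidin-3-yl]ethan-1-one F4. Its chlorotitanium enolate (TiCl4, iPr2NEt, N-methyl-2-pyrrolidinone, −78 °C) should add to 11 in the same syn sense to give (2S,3S)-3-(4-benzyloxy-3-methoxyphenyl)-3-hydroxy-2-{2-(TBSO)-5-[3-(TBSO)propyl]-3-methoxyphenyl}-1-[(S)-4-benzyl-2-thioxo-1,3-thiazolidin-3-yl]propan-1-one F5. The more labile thioimide is cleaved by NaBH4 at low temperature, returning at 15.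

**Step 10.** The likely failures are alkylation at the secondary benzylic oxygen, double benzylation, or silyl transfer from the phenol at 90 °C. The fallback replaces reagent-based regioselection by order of events. It sets out from 14: TBSOTf and 2,6-lutidine give the O-TBS ether of 14, (S)-4-benzyl-3-[(2S,3S)-3-(4-benzyloxy-3-methoxyphenyl)-3-(TBSO)-2-{2-(TBSO)-5-[3-(TBSO)propyl]-3-methoxyphenyl}propanoyl]oxazolidin-2-one F6. LiBH4 gives (2R,3S)-3-(4-benzyloxy-3-methoxyphenyl)-3-(TBSO)-2-{2-(TBSO)-5-[3-(TBSO)propyl]-3-methoxyphenyl}propan-1-ol F7, in which only the primary hydroxyl is free. Neutral benzylation (2-benzyloxy-1-methylpyridinium triflate, MgO, PhCF3, 85 °C) gives the secondary O-TBS ether of 17, tert-butyl{[(1S,2R)-3-(benzyloxy)-1-(4-benzyloxy-3-methoxyphenyl)-2-{2-(TBSO)-5-[3-(TBSO)propyl]-3-methoxyphenyl}propyl]oxy}dimethylsilane F8. Excess TBAF removes all three silyl groups, returning at 18.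

**Step 14.** The likely failures are hydrogenolytic opening of the benzylic O1–C2 bond during the slower cleavage of the primary benzyl ether, and ionisation at C2 while the sulfate is protonated. The fallback removes the alkyl benzyl ether from the design, so that hydrogen only has to cleave the fast aryl benzyl ether. It sets out from 15:
- PivCl and pyridine at 0 °C acylate the primary hydroxyl to (2R,3S)-3-(4-benzyloxy-3-methoxyphenyl)-3-hydroxy-2-{2-(TBSO)-5-[3-(TBSO)propyl]-3-methoxyphenyl}propyl pivalate F9.
- TBAF/AcOH gives (2R,3S)-3-(4-benzyloxy-3-methoxyphenyl)-3-hydroxy-2-[2-hydroxy-5-(3-hydroxypropyl)-3-methoxyphenyl]propyl pivalate F10.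
- Catalytic TsOH closes ring B to [(2S,3R)-2-(4-benzyloxy-3-methoxyphenyl)-5-(3-hydroxypropyl)-7-methoxy-2,3-dihydro-1-benzofuran-3-yl]methyl pivalate F11.
- SO3·pyridine then NaHCO3 give sodium 3-[(2S,3R)-2-(4-benzyloxy-3-methoxyphenyl)-7-methoxy-3-(pivaloyloxymethyl)-2,3-dihydro-1-benzofuran-5-yl]propyl sulfate F12.
- NaOMe in MeOH removes the pivalate to sodium 3-[(2S,3R)-2-(4-benzyloxy-3-methoxyphenyl)-3-(hydroxymethyl)-7-methoxy-2,3-dihydro-1-benzofuran-5-yl]propyl sulfate F13.
- A brief hydrogenolysis over Pd/C returns to the route at 22, which is protonated as in step 14.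

## Further compounds

F1 | step 12 | (1R,2R)-3-(benzyloxy)-1-(4-benzyloxy-3-methoxyphenyl)-2-{2-(TBSO)-5-[3-(TBSO)propyl]-3-methoxyphenyl}propyl 4-nitrobenzoate | COc1cc([C@H](OC(=O)c2ccc([N+](=O)[O-])cc2)[C@@H](COCc2ccccc2)c2cc(CCCO[Si](C)(C)C(C)(C)C)cc(OC)c2O[Si](C)(C)C(C)(C)C)ccc1OCc1ccccc1
F2 | step 12 | (1R,2R)-3-(benzyloxy)-1-(4-benzyloxy-3-methoxyphenyl)-2-{5-[3-(TBSO)propyl]-2-hydroxy-3-methoxyphenyl}propan-1-ol | COc1cc([C@H](O)[C@@H](COCc2ccccc2)c2cc(CCCO[Si](C)(C)C(C)(C)C)cc(OC)c2O)ccc1OCc1ccccc1
F3 | step 12 | tert-butyl{3-[(2S,3R)-2-(4-benzyloxy-3-methoxyphenyl)-3-(benzyloxymethyl)-7-methoxy-2,3-dihydro-1-benzofuran-5-yl]propoxy}dimethylsilane | COc1cc([C@H]2Oc3c(OC)cc(CCCO[Si](C)(C)C(C)(C)C)cc3[C@@H]2COCc2ccccc2)ccc1OCc1ccccc1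
F4 | step 8 | 2-{2-(TBSO)-5-[3-(TBSO)propyl]-3-methoxyphenyl}-1-[(S)-4-benzyl-2-thioxo-1,3-thiazolidin-3-yl]ethan-1-one | O=C(Cc1cc(CCCO[Si](C)(C)C(C)(C)C)cc(OC)c1O[Si](C)(C)C(C)(C)C)N1C(=S)SC[C@@H]1Cc1ccccc1
F5 | step 8 | (2S,3S)-3-(4-benzyloxy-3-methoxyphenyl)-3-hydroxy-2-{2-(TBSO)-5-[3-(TBSO)propyl]-3-methoxyphenyl}-1-[(S)-4-benzyl-2-thioxo-1,3-thiazolidin-3-yl]propan-1-one | COc1cc([C@@H](O)[C@@H](C(=O)N2C(=S)SC[C@@H]2Cc2ccccc2)c2cc(CCCO[Si](C)(C)C(C)(C)C)cc(OC)c2O[Si](C)(C)C(C)(C)C)ccc1OCc1ccccc1
F6 | step 10 | (S)-4-benzyl-3-[(2S,3S)-3-(4-benzyloxy-3-methoxyphenyl)-3-(TBSO)-2-{2-(TBSO)-5-[3-(TBSO)propyl]-3-methoxyphenyl}propanoyl]oxazolidin-2-one | COc1cc([C@@H](O[Si](C)(C)C(C)(C)C)[C@@H](C(=O)N2C(=O)OC[C@@H]2Cc2ccccc2)c2cc(CCCO[Si](C)(C)C(C)(C)C)cc(OC)c2O[Si](C)(C)C(C)(C)C)ccc1OCc1ccccc1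
F7 | step 10 | (2R,3S)-3-(4-benzyloxy-3-methoxyphenyl)-3-(TBSO)-2-{2-(TBSO)-5-[3-(TBSO)propyl]-3-methoxyphenyl}propan-1-ol | COc1cc([C@@H](O[Si](C)(C)C(C)(C)C)[C@@H](CO)c2cc(CCCO[Si](C)(C)C(C)(C)C)cc(OC)c2O[Si](C)(C)C(C)(C)C)ccc1OCc1ccccc1
F8 | step 10 | tert-butyl{[(1S,2R)-3-(benzyloxy)-1-(4-benzyloxy-3-methoxyphenyl)-2-{2-(TBSO)-5-[3-(TBSO)propyl]-3-methoxyphenyl}propyl]oxy}dimethylsilane | COc1cc([C@@H](O[Si](C)(C)C(C)(C)C)[C@@H](COCc2ccccc2)c2cc(CCCO[Si](C)(C)C(C)(C)C)cc(OC)c2O[Si](C)(C)C(C)(C)C)ccc1OCc1ccccc1
F9 | step 14 | (2R,3S)-3-(4-benzyloxy-3-methoxyphenyl)-3-hydroxy-2-{2-(TBSO)-5-[3-(TBSO)propyl]-3-methoxyphenyl}propyl pivalate | COc1cc([C@@H](O)[C@@H](COC(=O)C(C)(C)C)c2cc(CCCO[Si](C)(C)C(C)(C)C)cc(OC)c2O[Si](C)(C)C(C)(C)C)ccc1OCc1ccccc1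
F10 | step 14 | (2R,3S)-3-(4-benzyloxy-3-methoxyphenyl)-3-hydroxy-2-[2-hydroxy-5-(3-hydroxypropyl)-3-methoxyphenyl]propyl pivalate | COc1cc([C@@H](O)[C@@H](COC(=O)C(C)(C)C)c2cc(CCCO)cc(OC)c2O)ccc1OCc1ccccc1
F11 | step 14 | [(2S,3R)-2-(4-benzyloxy-3-methoxyphenyl)-5-(3-hydroxypropyl)-7-methoxy-2,3-dihydro-1-benzofuran-3-yl]methyl pivalate | COc1cc([C@H]2Oc3c(OC)cc(CCCO)cc3[C@@H]2COC(=O)C(C)(C)C)ccc1OCc1ccccc1
F12 | step 14 | sodium 3-[(2S,3R)-2-(4-benzyloxy-3-methoxyphenyl)-7-methoxy-3-(pivaloyloxymethyl)-2,3-dihydro-1-benzofuran-5-yl]propyl sulfate | COc1cc([C@H]2Oc3c(OC)cc(CCCOS(=O)(=O)[O-])cc3[C@@H]2COC(=O)C(C)(C)C)ccc1OCc1ccccc1.[Na+]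
F13 | step 14 | sodium 3-[(2S,3R)-2-(4-benzyloxy-3-methoxyphenyl)-3-(hydroxymethyl)-7-methoxy-2,3-dihydro-1-benzofuran-5-yl]propyl sulfate | COc1cc([C@H]2Oc3c(OC)cc(CCCOS(=O)(=O)[O-])cc3[C@@H]2CO)ccc1OCc1ccccc1.[Na+]
A1 | alternative 1 | 1-[(2S,3R)-2-(4-benzyloxy-3-methoxyphenyl)-3-(benzyloxymethyl)-5-[3-(tert-butyldimethylsilyloxy)propyl]-2,3-dihydro-1-benzofuran-7-yl]ethan-1-one | COc1cc([C@H]2Oc3c(C(C)=O)cc(CCCO[Si](C)(C)C(C)(C)C)cc3[C@@H]2COCc2ccccc2)ccc1OCc1ccccc1
A2 | alternative 2 | methyl (2S,3R)-2-(4-benzyloxy-3-methoxyphenyl)-5-[3-(tert-butyldimethylsilyloxy)propyl]-7-methoxy-2,3-dihydro-1-benzofuran-3-carboxylate (cis) | COc1cc([C@H]2Oc3c(OC)cc(CCCO[Si](C)(C)C(C)(C)C)cc3[C@H]2C(=O)OC)ccc1OCc1ccccc1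
A3 | alternative 3 | (2S,3R)-2-(4-benzyloxy-3-methoxyphenyl)-3-(benzyloxymethyl)-5-[3-(tert-butyldimethylsilyloxy)propyl]-2,3-dihydro-1-benzofuran-7-ol | COc1cc([C@H]2Oc3c(O)cc(CCCO[Si](C)(C)C(C)(C)C)cc3[C@@H]2COCc2ccccc2)ccc1OCc1ccccc1
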